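**Retrosynthetic overview**

1. Target ⇐ its octa-O-TBS ether ⇐ bis-ketone in which both Ar–CH2–Ar carbons are still C=O. The C=O → CH2 change goes through radicals, not cations, because each ether CH2 is para to the C4 oxygen and next to the C2 side chain.
2. Bis-ketone ⇐ bis-ynone + 2 × 1-bromo-2,3-bis(silyloxy)cyclohexa-1,3-diene: in each ring B the bonds C2–C3 and C1–C6 are cut (Diels–Alder) and a C2H4 bridge is put back (retro-Diels–Alder).
3. Feature: in each inner ring B (C1 CH2O, C2 CH2Ar, C3 Br, C4 OH, C5 OH, C6 H) the neighbours C1 and C2 are the two carbons of one alkyne. The CH2–O–CH2 bridge between the two C1 atoms is therefore dipropargyl ether, and C3(Br)–C4(O)–C5(O)–C6(H) is a brominated catechol diene.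
4. Bis-ynone ⇐ dipropargyl ether + 2 × 2,3-dibromo-4,5-bis(silyloxy)benzaldehyde (rings A, from 5-bromovanillin); diene ⇐ cyclohexane-1,2-dione.
5. Ring order: rings A are bought as 5-bromovanillin; both rings B are closed together in the key step.

Key step: step 8

Remark: 5-bromovanillin is taken as the commercial source of rings A; the target has no stereocenter, so carbinol and bridgehead centers that arise on the way are carried as diastereomer mixtures and are all removed again.

**Route**

Step 1
Reactants: 1 5-bromovanillin (3-bromo-4-hydroxy-5-methoxybenzaldehyde)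
Product: 2 2,3-dibromo-4-hydroxy-5-methoxybenzaldehyde
Conditions: Br2 (1.2 equiv), Fe powder (cat.), NaOAc, AcOH, rt
Reagents that add atoms: bromine, BrBr
Why: Electrophilic aromatic bromination; both ortho positions and the para position of the phenol are occupied, so the methoxy group should direct the second bromine to its free para position, which becomes C2 of the new numbering.

Step 2
Reactants: 2 2,3-dibromo-4-hydroxy-5-methoxybenzaldehyde
Product: 3 2,3-dibromo-4,5-dihydroxybenzaldehyde
Conditions: BBr3 (3 equiv), CH2Cl2, −78 °C to rt; then H2O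
Reagents that add atoms: none
Why: Lewis acid cleavage of an aryl methyl ether (boron on oxygen, bromide SN2 at methyl), which should leave the aldehyde and the aryl bromides untouched.

Step 3
Reactants: 3 2,3-dibromo-4,5-dihydroxybenzaldehyde
Product: 4 2,3-dibromo-4,5-bis(tert-butyldimethylsilyloxy)benzaldehyde
Conditions: TBSCl (2.5 equiv), imidazole (5 equiv), DMF, rt to 40 °C
Reagents that add atoms: tert-butyldimethylsilyl chloride, CC(C)(C)[Si](C)(C)Cl
Why: Imidazole-promoted silylation of phenols; the C4 phenol is flanked by Br and OTBS but is acidic, so gentle warming should complete the bis-silylation.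

Step 4
Reactants: 5 dipropargyl ether; 4 2,3-dibromo-4,5-bis(tert-butyldimethylsilyloxy)benzaldehyde (2.1 equiv)
Product: 7 bis{4-[2,3-dibromo-4,5-bis(tert-butyldimethylsilyloxy)phenyl]-4-hydroxybut-2-ynyl} ether (meso and racemic diol), via dilithium bis-acetylide 6 (not isolated)
Conditions: n-BuLi (2.0 equiv), THF, −78 °C; then 4, −78 to −20 °C; aq NH4Cl
Reagents that add atoms: none
Why: 1,2-addition of a lithium acetylide to an aldehyde, done at both ends; alkynyllithiums do not exchange with aryl bromides, and the two carbinol centers form without control and are erased in step 5.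

Step 5
Reactants: 7 bis{4-[2,3-dibromo-4,5-bis(tert-butyldimethylsilyloxy)phenyl]-4-hydroxybut-2-ynyl} ether
Product: 8 bis{4-[2,3-dibromo-4,5-bis(tert-butyldimethylsilyloxy)phenyl]-4-oxobut-2-ynyl} ether
Conditions: MnO2 (activated, excess), CH2Cl2, rt
Reagents that add atoms: none
Why: MnO2 oxidation of alcohols that are both benzylic and propargylic, a neutral method that should spare the silyl ethers and the sensitive ynones.

Step 6
Reactants: 9 cyclohexane-1,2-dione
Product: 10 3-bromo-2-hydroxycyclohex-2-en-1-one (enol form of 3-bromocyclohexane-1,2-dione)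
Conditions: NBS (1.0 equiv), CH2Cl2, 0 °C to rt
Reagents that add atoms: N-bromosuccinimide, O=C1CCC(=O)N1Br
Why: Electrophilic bromination of the enol of the dione at C3, after which the product should re-enolise toward the brominated carbon.

Step 7
Reactants: 10 3-bromo-2-hydroxycyclohex-2-en-1-one
Product: 12 1-bromo-2,3-bis(tert-butyldimethylsilyloxy)cyclohexa-1,3-diene, via mono-silylated enone 11 (not isolated)
Conditions: TBSOTf (2.4 equiv), Et3N (4 equiv), CH2Cl2, −78 to 0 °C; filtration through basic alumina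
Reagents that add atoms: tert-butyldimethylsilyl trifluoromethanesulfonate, CC(C)(C)[Si](C)(C)OS(=O)(=O)C(F)(F)F
Why: O-silylation of the enol followed by soft enolisation (silyl triflate and amine) of the ketone toward its only α-CH2, the kinetic course known for enones, should give the cross-conjugated 2,3-bis(silyloxy) diene in the way the bromine-free diene is made from the dione.

Step 8
Reactants: 8 bis{4-[2,3-dibromo-4,5-bis(tert-butyldimethylsilyloxy)phenyl]-4-oxobut-2-ynyl} ether; 12 1-bromo-2,3-bis(tert-butyldimethylsilyloxy)cyclohexa-1,3-diene (5 equiv)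
Product: 14 bis{3-bromo-2-[2,3-dibromo-4,5-bis(tert-butyldimethylsilyloxy)benzoyl]-4,5-bis(tert-butyldimethylsilyloxy)benzyl} ether, via bis(bicyclo[2.2.2]octadiene) adduct 13 (not isolated)
Conditions: BHT (cat.), mesitylene, 110 °C, then 185 °C, sealed tube, argon
Reagents that add atoms: none
Why: Each ynone of 8 should take up one molecule of 12 in a thermal, asynchronous Diels–Alder reaction in which the electrophilic β-carbon (carrying CH2O, future C1) bonds first to the unsubstituted diene terminus (future C6) and the acyl-bearing α-carbon (future C2) then bonds to the C–Br terminus (future C3); the bicyclo[2.2.2]octa-2,5-dienes of 13 then lose their CH2–CH2 bridge as ethylene in a retro-Diels–Alder reaction driven by aromatisation, so that C3–Br and the C4 and C5 silyl ethers arrive in fixed positions. The closest known reaction type is the Alder–Rickert synthesis of aryl silyl ethers from 2-silyloxycyclohexa-1,3-dienes and acetylenic ketones or esters, and dienes with a halogen at a terminus are known to give bridgehead halides in Diels–Alder reactions. Each ring B is closed by an intermolecular [4+2] cycloaddition that forms C2–C3 and C1–C6 (six-membered carbocycle, both rings closed in the same operation), and no stereocenter survives because the bridgehead centers of 13 become aromatic carbons. The step needs one orientation of addition at both ynones: this should follow from the polarisation of the ynone (largest acceptor coefficient at the β-carbon) matched with a diene whose two termini are both enol ether β-carbons but whose brominated terminus is less nucleophilic and more hindered, the pattern that places a terminal substituent of a diene next to the acceptor-bearing carbon. An excess of 12 and a cycloaddition held at 110 °C before the temperature is raised should bring both ends to reaction before the diene isomerises by 1,5-hydrogen shift.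

Step 9
Reactants: 14 bis{3-bromo-2-[2,3-dibromo-4,5-bis(tert-butyldimethylsilyloxy)benzoyl]-4,5-bis(tert-butyldimethylsilyloxy)benzyl} ether
Product: 15 bis{3-bromo-2-[(2,3-dibromo-4,5-bis(tert-butyldimethylsilyloxy)phenyl)(hydroxy)methyl]-4,5-bis(tert-butyldimethylsilyloxy)benzyl} ether (mixture of diastereomers)
Conditions: i-Bu2AlH (3 equiv), CH2Cl2, −78 to 0 °C; aq potassium sodium tartrate
Reagents that add atoms: none
Why: Hydride reduction of a hindered diaryl ketone by an aluminium hydride that tolerates aryl bromides and aryl silyl ethers; the two carbinol centers form without control and are removed in step 11.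

Step 10
Reactants: 15 bis{3-bromo-2-[(2,3-dibromo-4,5-bis(tert-butyldimethylsilyloxy)phenyl)(hydroxy)methyl]-4,5-bis(tert-butyldimethylsilyloxy)benzyl} ether
Product: 16 bis[3,5-bis(trifluoromethyl)benzoate] of 15 (mixture of diastereomers)
Conditions: 3,5-(CF3)2C6H3COCl (3 equiv), Et3N, DMAP (cat.), CH2Cl2, 0 °C to rt; filtration through Et3N-deactivated silica
Reagents that add atoms: 3,5-bis(trifluoromethyl)benzoyl chloride, O=C(Cl)c1cc(C(F)(F)F)cc(C(F)(F)F)c1
Why: DMAP-catalysed acylation of a secondary alcohol under neutral, non-ionising conditions installs an electron-poor benzoate that serves as the electron acceptor in step 11.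

Step 11
Reactants: 16 bis[3,5-bis(trifluoromethyl)benzoate] of 15
Product: 17 bis{3-bromo-2-[2,3-dibromo-4,5-bis(tert-butyldimethylsilyloxy)benzyl]-4,5-bis(tert-butyldimethylsilyloxy)benzyl} ether
Conditions: [Ir(ppy)2(dtbbpy)]PF6 (2 mol %), i-Pr2NEt (4 equiv), H2O, MeCN/THF, blue LED (455 nm), 40 °C
Reagents that add atoms: none
Why: Visible-light photoredox deoxygenation of benzylic 3,5-bis(trifluoromethyl)benzoates: the reduced photocatalyst passes one electron to the benzoate, the radical anion splits into carboxylate and a doubly benzylic radical that is reduced to C–H, so no cation arises that the neighbouring ether oxygen could capture or that would cleave the acid-labile dibenzyl ether, and the aryl bromides lie at far more negative potentials.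

Step 12
Reactants: 17 bis{3-bromo-2-[2,3-dibromo-4,5-bis(tert-butyldimethylsilyloxy)benzyl]-4,5-bis(tert-butyldimethylsilyloxy)benzyl} ether
Product: 18 bis[3-bromo-2-(2,3-dibromo-4,5-dihydroxybenzyl)-4,5-dihydroxybenzyl] ether (CNP0255526.0)
Conditions: TBAF (10 equiv), AcOH (10 equiv), THF, 0 °C, argon; aq NaH2PO4 work-up
Reagents that add atoms: none
Why: Fluoride cleavage of aryl silyl ethers driven by Si–F bond formation; the acetic acid buffer should keep the phenols protonated, which holds back 1,6-elimination of the para-hydroxybenzyl ether and oxidation of the catechols.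

**Compound list**

1 | 5-bromovanillin (3-bromo-4-hydroxy-5-methoxybenzaldehyde) | COc1cc(C=O)cc(Br)c1O | starting material
2 | 2,3-dibromo-4-hydroxy-5-methoxybenzaldehyde | COc1cc(C=O)c(Br)c(Br)c1O | intermediate
3 | 2,3-dibromo-4,5-dihydroxybenzaldehyde | Oc1cc(C=O)c(Br)c(Br)c1O | intermediate
4 | 2,3-dibromo-4,5-bis(tert-butyldimethylsilyloxy)benzaldehyde | O=Cc1cc(O[Si](C)(C)C(C)(C)C)c(O[Si](C)(C)C(C)(C)C)c(Br)c1Br | intermediate
5 | dipropargyl ether | C#CCOCC#C | starting material
6 | dilithium bis-acetylide of dipropargyl ether | [Li]C#CCOCC#C[Li] | intermediate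
7 | bis{4-[2,3-dibromo-4,5-bis(tert-butyldimethylsilyloxy)phenyl]-4-hydroxybut-2-ynyl} ether (meso and racemic mixture) | OC(C#CCOCC#CC(O)c1cc(O[Si](C)(C)C(C)(C)C)c(O[Si](C)(C)C(C)(C)C)c(Br)c1Br)c1cc(O[Si](C)(C)C(C)(C)C)c(O[Si](C)(C)C(C)(C)C)c(Br)c1Br | intermediate
8 | bis{4-[2,3-dibromo-4,5-bis(tert-butyldimethylsilyloxy)phenyl]-4-oxobut-2-ynyl} ether | O=C(C#CCOCC#CC(=O)c1cc(O[Si](C)(C)C(C)(C)C)c(O[Si](C)(C)C(C)(C)C)c(Br)c1Br)c1cc(O[Si](C)(C)C(C)(C)C)c(O[Si](C)(C)C(C)(C)C)c(Br)c1Br | intermediate
9 | cyclohexane-1,2-dione | O=C1CCCCC1=O | starting material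
10 | 3-bromo-2-hydroxycyclohex-2-en-1-one | O=C1CCCC(Br)=C1O | intermediate
11 | 3-bromo-2-(tert-butyldimethylsilyloxy)cyclohex-2-en-1-one | O=C1CCCC(Br)=C1O[Si](C)(C)C(C)(C)C | intermediate
12 | 1-bromo-2,3-bis(tert-butyldimethylsilyloxy)cyclohexa-1,3-diene | BrC1=C(O[Si](C)(C)C(C)(C)C)C(O[Si](C)(C)C(C)(C)C)=CCC1 | intermediate
13 | bis({1-bromo-2-[2,3-dibromo-4,5-bis(tert-butyldimethylsilyloxy)benzoyl]-5,6-bis(tert-butyldimethylsilyloxy)bicyclo[2.2.2]octa-2,5-dien-3-yl}methyl) ether (each bicycle racemic, mixture of diastereomers) | O(CC1=C(C(=O)c2cc(O[Si](C)(C)C(C)(C)C)c(O[Si](C)(C)C(C)(C)C)c(Br)c2Br)C2(Br)CCC1C(O[Si](C)(C)C(C)(C)C)=C2O[Si](C)(C)C(C)(C)C)CC1=C(C(=O)c2cc(O[Si](C)(C)C(C)(C)C)c(O[Si](C)(C)C(C)(C)C)c(Br)c2Br)C2(Br)CCC1C(O[Si](C)(C)C(C)(C)C)=C2O[Si](C)(C)C(C)(C)C | intermediate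
14 | bis{3-bromo-2-[2,3-dibromo-4,5-bis(tert-butyldimethylsilyloxy)benzoyl]-4,5-bis(tert-butyldimethylsilyloxy)benzyl} ether | O=C(c1cc(O[Si](C)(C)C(C)(C)C)c(O[Si](C)(C)C(C)(C)C)c(Br)c1Br)c1c(Br)c(O[Si](C)(C)C(C)(C)C)c(O[Si](C)(C)C(C)(C)C)cc1COCc1cc(O[Si](C)(C)C(C)(C)C)c(O[Si](C)(C)C(C)(C)C)c(Br)c1C(=O)c1cc(O[Si](C)(C)C(C)(C)C)c(O[Si](C)(C)C(C)(C)C)c(Br)c1Br | intermediate
15 | bis{3-bromo-2-[(2,3-dibromo-4,5-bis(tert-butyldimethylsilyloxy)phenyl)(hydroxy)methyl]-4,5-bis(tert-butyldimethylsilyloxy)benzyl} ether (mixture of diastereomers) | OC(c1cc(O[Si](C)(C)C(C)(C)C)c(O[Si](C)(C)C(C)(C)C)c(Br)c1Br)c1c(Br)c(O[Si](C)(C)C(C)(C)C)c(O[Si](C)(C)C(C)(C)C)cc1COCc1cc(O[Si](C)(C)C(C)(C)C)c(O[Si](C)(C)C(C)(C)C)c(Br)c1C(O)c1cc(O[Si](C)(C)C(C)(C)C)c(O[Si](C)(C)C(C)(C)C)c(Br)c1Br | intermediate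
16 | bis[3,5-bis(trifluoromethyl)benzoate] of 15 (mixture of diastereomers) | O=C(OC(c1cc(O[Si](C)(C)C(C)(C)C)c(O[Si](C)(C)C(C)(C)C)c(Br)c1Br)c1c(Br)c(O[Si](C)(C)C(C)(C)C)c(O[Si](C)(C)C(C)(C)C)cc1COCc1cc(O[Si](C)(C)C(C)(C)C)c(O[Si](C)(C)C(C)(C)C)c(Br)c1C(OC(=O)c1cc(C(F)(F)F)cc(C(F)(F)F)c1)c1cc(O[Si](C)(C)C(C)(C)C)c(O[Si](C)(C)C(C)(C)C)c(Br)c1Br)c1cc(C(F)(F)F)cc(C(F)(F)F)c1 | intermediate
17 | bis{3-bromo-2-[2,3-dibromo-4,5-bis(tert-butyldimethylsilyloxy)benzyl]-4,5-bis(tert-butyldimethylsilyloxy)benzyl} ether | C(c1cc(O[Si](C)(C)C(C)(C)C)c(O[Si](C)(C)C(C)(C)C)c(Br)c1Br)c1c(Br)c(O[Si](C)(C)C(C)(C)C)c(O[Si](C)(C)C(C)(C)C)cc1COCc1cc(O[Si](C)(C)C(C)(C)C)c(O[Si](C)(C)C(C)(C)C)c(Br)c1Cc1cc(O[Si](C)(C)C(C)(C)C)c(O[Si](C)(C)C(C)(C)C)c(Br)c1Br | intermediate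
18 | bis[3-bromo-2-(2,3-dibromo-4,5-dihydroxybenzyl)-4,5-dihydroxybenzyl] ether (CNP0255526.0) | Oc1cc(Cc2c(COCc3cc(O)c(O)c(Br)c3Cc3cc(O)c(O)c(Br)c3Br)cc(O)c(O)c2Br)c(Br)c(Br)c1O | target

**Step count and risks**

Total step count: 12. Longest linear sequence: 10 steps (steps 1 to 5 and 8 to 12); the diene arm is steps 6 and 7.

Steps most likely to fail:

1. Step 8. Bond formation at the fully substituted, bromine-bearing diene terminus may be too slow, so that 1,5-hydrogen shift of the diene, loss of silyl groups or reaction at only one ynone takes over; the orientation of addition may also be reversed. The fallback builds ring B on a benzene ring that already carries the bromine and makes the C2–carbinol bond by arylmagnesium addition; it sets out from 1 and 4 and comes back at 15.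
   - Iodination of 1 (ICl, AcOH) at the position para to methoxy, the site that takes bromine in step 1, should give 3-bromo-4-hydroxy-2-iodo-5-methoxybenzaldehyde F1.
   - Demethylation with BBr3 should give 3-bromo-4,5-dihydroxy-2-iodobenzaldehyde F2, and silylation (TBSCl, imidazole, DMF) 3-bromo-4,5-bis(tert-butyldimethylsilyloxy)-2-iodobenzaldehyde F3.
   - Reductive self-etherification of F3 (Et3SiH, TMSOTf cat., CH2Cl2, −78 °C) should give bis[3-bromo-4,5-bis(tert-butyldimethylsilyloxy)-2-iodobenzyl] ether F4 with the central ether in place.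
   - Iodine–magnesium exchange at both C–I bonds (i-PrMgCl·LiCl, THF, −40 °C), which leaves C–Br bonds alone, should give the bis(arylmagnesium chloride) F5; its addition to aldehyde 4 gives bis-carbinol 15, from which steps 10 to 12 follow.

2. Step 11. Electron transfer may reach carbon–bromine bonds (reductive debromination), the activated diarylmethyl ester may ionise before it is reduced so that the neighbouring ether oxygen closes a 1,3-dihydroisobenzofuran, or silyl groups may be lost in the amine and water medium. The fallback is a tin hydride radical chain in an anhydrous, non-basic medium; it sets out from 15 and comes back at 17.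
   - 1,1'-Thiocarbonyldiimidazole and DMAP in 1,2-dichloroethane at 60 °C should give the bis(O-diarylmethyl imidazole-1-carbothioate) F6.
   - Bu3SnH (added slowly) and AIBN in toluene at 80 °C should give 17 by Barton–McCombie deoxygenation through the same doubly benzylic radical.

3. Step 12. Once the C4 phenoxide of ring B is free, 1,6-elimination to a para-quinone methide may cleave the central ether, and the bromocatechols may be oxidised by air. The fallback exchanges the protecting group so that no phenoxide is left free; it sets out from 17 and comes back at 18.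
   - CsF and excess Ac2O in DMF at 0 °C should acetylate each phenoxide as it is released and give the octaacetate F7.
   - The aryl acetates are then removed at neutral pH with NH4OAc in THF/H2O at rt to give 18.

**Further compounds**

F1 | step 8 | 3-bromo-4-hydroxy-2-iodo-5-methoxybenzaldehyde | COc1cc(C=O)c(I)c(Br)c1O
F2 | step 8 | 3-bromo-4,5-dihydroxy-2-iodobenzaldehyde | Oc1cc(C=O)c(I)c(Br)c1O
F3 | step 8 | 3-bromo-4,5-bis(tert-butyldimethylsilyloxy)-2-iodobenzaldehyde | O=Cc1cc(O[Si](C)(C)C(C)(C)C)c(O[Si](C)(C)C(C)(C)C)c(Br)c1I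
F4 | step 8 | bis[3-bromo-4,5-bis(tert-butyldimethylsilyloxy)-2-iodobenzyl] ether | Ic1c(Br)c(O[Si](C)(C)C(C)(C)C)c(O[Si](C)(C)C(C)(C)C)cc1COCc1cc(O[Si](C)(C)C(C)(C)C)c(O[Si](C)(C)C(C)(C)C)c(Br)c1I
F5 | step 8 | bis(arylmagnesium chloride) from F4 | Cl[Mg]c1c(Br)c(O[Si](C)(C)C(C)(C)C)c(O[Si](C)(C)C(C)(C)C)cc1COCc1cc(O[Si](C)(C)C(C)(C)C)c(O[Si](C)(C)C(C)(C)C)c(Br)c1[Mg]Cl
F6 | step 11 | bis(O-diarylmethyl imidazole-1-carbothioate) of 15 | S=C(OC(c1cc(O[Si](C)(C)C(C)(C)C)c(O[Si](C)(C)C(C)(C)C)c(Br)c1Br)c1c(Br)c(O[Si](C)(C)C(C)(C)C)c(O[Si](C)(C)C(C)(C)C)cc1COCc1cc(O[Si](C)(C)C(C)(C)C)c(O[Si](C)(C)C(C)(C)C)c(Br)c1C(OC(=S)n1ccnc1)c1cc(O[Si](C)(C)C(C)(C)C)c(O[Si](C)(C)C(C)(C)C)c(Br)c1Br)n1ccnc1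
F7 | step 12 | octaacetate of 18 | CC(=O)Oc1cc(Cc2c(COCc3cc(OC(C)=O)c(OC(C)=O)c(Br)c3Cc3cc(OC(C)=O)c(OC(C)=O)c(Br)c3Br)cc(OC(C)=O)c(OC(C)=O)c2Br)c(Br)c(Br)c1OC(C)=O
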